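**Plan**

1. Retrosynthesis: the first cut is the bond between the outer vinylic CH and C5 of the resorcinol ring (ring B). The second is the C=C of the bridge, which returns to a formyl group on the phenol ring (ring A) plus one carbon of a malonate. The third is the ring A C3–CH2 bond to the geranyl chain.
2. Forward: both benzene rings are bought. 4-Hydroxybenzaldehyde (1) is C-geranylated ortho to its hydroxyl with geranyl bromide (2) to give aldehyde 3, and 1-iodo-3,5-dimethoxybenzene (4) is demethylated to 5-iodoresorcinol (5).
3. Then 3, 5 and malonic acid (6) are joined in one operation: Knoevenagel–Doebner condensation to cinnamic acid 7, decarboxylation to vinylphenol 8, and Mizoroki–Heck arylation to schweinfurthin I (9), with none of the three phenols protected.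
4. Enabling feature: the free hydroxyl at C4 of ring A stands para to C1, the carbon that carries the bridge, so 7 can tautomerise to a para-quinone methide and lose CO2. The two hydroxyls of ring B stand meta to the C–I carbon, so they need no protection.
5. Stereochemistry: there is no stereocentre. The 2E alkene of the chain is bought with 2 and kept by SN2 alkylation; the E stilbene alkene is set by syn-insertion and syn-β-hydride elimination in the Heck stage.

Key step: step 3

Remark: "geranyl" stands for (2E)-3,7-dimethylocta-2,6-dien-1-yl throughout.

**Route**

Step 1
Reactants: 1 4-hydroxybenzaldehyde; 2 geranyl bromide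
Product: 3 3-geranyl-4-hydroxybenzaldehyde
Conditions: KOH (1 equiv per 1), H2O, rt, 24 h, 1 in twofold excess over 2; then AcOH to pH 5, extraction of the phenolic product into dilute base, chromatography
Reagents that add atoms: none
Why: C-alkylation of an ambident phenoxide, in which water masks the phenoxide oxygen by hydrogen bonding so that the soft primary allylic bromide is attacked in SN2 fashion by the ring carbon ortho to the oxygen (the para carbon carries the formyl group), the dienone re-aromatises, the 2E alkene is untouched, and the excess of 1 holds back a second alkylation.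

Step 2
Reactants: 4 1-iodo-3,5-dimethoxybenzene
Product: 5 5-iodoresorcinol (5-iodobenzene-1,3-diol)
Conditions: BBr3 (3 equiv), CH2Cl2, −78 °C to rt; then H2O, 0 °C
Reagents that add atoms: none
Why: Lewis-acid cleavage of aryl methyl ethers, in which BBr3 binds each ether oxygen, bromide attacks the methyl carbon (SN2) to give bromomethane and an aryloxyborane that water hydrolyses to the phenol, while the C–I bond, meta to both oxygens and so not prone to ipso-protonation, should survive.

Step 3
Reactants: 3 3-geranyl-4-hydroxybenzaldehyde; 5 5-iodoresorcinol; 6 malonic acid
Product: 9 schweinfurthin I, via cinnamic acid 7 (not isolated), via vinylphenol 8 (not isolated)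
Conditions: 5 (1.2 equiv), 6 (3 equiv), piperidine (5 equiv), Pd(PPh3)4 (5 mol %), LiCl (1 equiv), degassed DMF, 140 °C, argon, exclusion of light, all components charged at the outset; then aq NH4Cl work-up
Reagents that add atoms: none
Why: Piperidine condenses aldehyde 3 with malonic acid (Knoevenagel–Doebner, with loss of water and the first CO2) to cinnamic acid 7; because the hydroxyl at C4 of ring A is para to the side chain, 7 tautomerises to a para-quinone methide protonated at the carbon next to the carboxyl group, which expels the second CO2 and re-aromatises to vinylphenol 8. Pd(PPh3)4 then inserts into the C–I bond of 5, the arylpalladium iodide adds syn across the vinyl group of 8 with the aryl group going to the terminal carbon, and syn-β-hydride elimination releases the stilbene while piperidine takes up HI and returns zerovalent palladium. The closest known reaction type is the one-pot Knoevenagel–decarboxylation–Mizoroki–Heck sequence that turns 4-hydroxybenzaldehydes, malonic acid and aryl halides into hydroxystilbenes. No ring is closed and no stereocentre is made; the only new stereo-element, the E alkene, is set by the syn-insertion/syn-elimination pathway through the conformer with the two aryl groups anti, and it is also the thermodynamic isomer. The step needs chemoselectivity for the monosubstituted vinyl group over the two trisubstituted alkenes of the geranyl chain, which their substitution secures, and terminal rather than internal arylation, which the neutral pathway with halide on palladium and the steric bias of a styrene secure. The two hydroxyls of 5 are meta to iodine, so even as phenoxides they should slow the insertion little, and the wholly basic medium spares the acid-sensitive ortho-geranylphenol from cyclising to a chroman.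

**Compound list**

1 | 4-hydroxybenzaldehyde | O=Cc1ccc(O)cc1 | starting material
2 | geranyl bromide, (2E)-1-bromo-3,7-dimethylocta-2,6-diene | CC(C)=CCC/C(C)=C/CBr | starting material
3 | 3-[(2E)-3,7-dimethylocta-2,6-dien-1-yl]-4-hydroxybenzaldehyde | CC(C)=CCC/C(C)=C/Cc1cc(C=O)ccc1O | intermediate
4 | 1-iodo-3,5-dimethoxybenzene | COc1cc(I)cc(OC)c1 | starting material
5 | 5-iodobenzene-1,3-diol (5-iodoresorcinol) | Oc1cc(O)cc(I)c1 | intermediate
6 | malonic acid | OC(=O)CC(=O)O | starting material
7 | (2E)-3-{3-[(2E)-3,7-dimethylocta-2,6-dien-1-yl]-4-hydroxyphenyl}prop-2-enoic acid | CC(C)=CCC/C(C)=C/Cc1cc(/C=C/C(=O)O)ccc1O | intermediate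
8 | 2-[(2E)-3,7-dimethylocta-2,6-dien-1-yl]-4-ethenylphenol | CC(C)=CCC/C(C)=C/Cc1cc(C=C)ccc1O | intermediate
9 | schweinfurthin I, 5-[(E)-2-{3-[(2E)-3,7-dimethylocta-2,6-dien-1-yl]-4-hydroxyphenyl}ethenyl]benzene-1,3-diol | CC(C)=CCC/C(C)=C/Cc1cc(/C=C/c2cc(O)cc(O)c2)ccc1O | target

**Count and risks**

Total step count: 3. Longest linear sequence: 2 steps (step 1 then step 3, or step 2 then step 3).

Steps most likely to fail:

Step 3. The vinylphenol may polymerise at 140 °C before the arylpalladium species intercepts it. The catalyst may be deactivated by phenoxides and malonate. A palladium hydride may shift the benzylic–allylic alkene of the geranyl chain into conjugation. The fallback separates olefination from coupling and runs the coupling on protected phenols at lower temperature; it sets out from 3 and 5 and comes back at 9. Wittig methylenation of 3 (methyltriphenylphosphonium bromide, KOtBu, 3 equiv, THF, 0 °C to rt) should give vinylphenol 8, now isolated. Prompt acetylation (Ac2O, pyridine, 0 °C) should give 4-ethenyl-2-geranylphenyl acetate F1. 5 is acetylated in the same way to 5-iodo-1,3-phenylene diacetate F2. A two-component Mizoroki–Heck reaction of F1 with F2 (Pd(OAc)2, P(o-tol)3, Et3N, MeCN, 85 °C) should give schweinfurthin I triacetate F3, and K2CO3 in MeOH at rt should release 9 without acid.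

Step 1. O-alkylation may compete with C-alkylation, a second geranyl group may enter at the other ortho carbon, the allylic bromide may hydrolyse in water, and attack through its tertiary end may occur. The fallback replaces phenoxide alkylation by aryl copper alkylation; it sets out from 1 and 2 and comes back at 3. Bromination of 1 (Br2, AcOH, rt) should give 3-bromo-4-hydroxybenzaldehyde F4. Acetalisation (ethylene glycol, cat. TsOH, toluene, reflux with removal of water) should give 2-bromo-4-(1,3-dioxolan-2-yl)phenol F5. Etherification (MOMCl, i-Pr2NEt, CH2Cl2, 0 °C to rt) should give 2-[3-bromo-4-(methoxymethoxy)phenyl]-1,3-dioxolane F6. Bromine–lithium exchange (n-BuLi, THF, −78 °C), transmetalation with CuBr·SMe2 and SN2 alkylation with 2 should give 2-[3-geranyl-4-(methoxymethoxy)phenyl]-1,3-dioxolane F7 with the 2E alkene intact. Dilute HCl in THF/MeOH at rt should remove both acetals and return 3; this last operation must stay mild to avoid chroman formation.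

Step 2. Cleavage may stall after the first ether once the aryloxyborane has formed, and the water-soluble diol may be lost in the aqueous work-up. The fallback is a dealkylative silylation with non-aqueous release; it sets out from 4 and comes back at 5. Me3SiCl and NaI in MeCN at reflux should convert 4 into 1-iodo-3,5-bis(trimethylsilyloxy)benzene F8, with iodide attacking the methyl groups of the silyloxonium ions. Methanol at rt should then give 5 after evaporation.

**Further compounds**

F1 | step 3 | 4-ethenyl-2-[(2E)-3,7-dimethylocta-2,6-dien-1-yl]phenyl acetate | CC(C)=CCC/C(C)=C/Cc1cc(C=C)ccc1OC(C)=O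
F2 | step 3 | 5-iodo-1,3-phenylene diacetate | CC(=O)Oc1cc(I)cc(OC(C)=O)c1
F3 | step 3 | schweinfurthin I triacetate | CC(C)=CCC/C(C)=C/Cc1cc(/C=C/c2cc(OC(C)=O)cc(OC(C)=O)c2)ccc1OC(C)=O
F4 | step 1 | 3-bromo-4-hydroxybenzaldehyde | O=Cc1ccc(O)c(Br)c1
F5 | step 1 | 2-bromo-4-(1,3-dioxolan-2-yl)phenol | Oc1ccc(C2OCCO2)cc1Br
F6 | step 1 | 2-[3-bromo-4-(methoxymethoxy)phenyl]-1,3-dioxolane | COCOc1ccc(C2OCCO2)cc1Br
F7 | step 1 | 2-{3-[(2E)-3,7-dimethylocta-2,6-dien-1-yl]-4-(methoxymethoxy)phenyl}-1,3-dioxolane | CC(C)=CCC/C(C)=C/Cc1cc(C2OCCO2)ccc1OCOC
F8 | step 2 | 1-iodo-3,5-bis(trimethylsilyloxy)benzene | C[Si](C)(C)Oc1cc(I)cc(O[Si](C)(C)C)c1
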